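**Plan**

Numbering: ring B is C1 (side-chain carbon)–C2–C3–C4 (methyl carbon)–C4a–C8a; the arene carries O at C5 and the carboxyl at C7; the side chain runs from C11 (on C1) to C16 (CH2O).
Retrosynthetic cuts, in order: the C16–O acyl bond and the protecting groups; C2–C3 of ring B, by reinserting SO2 between C2 and C3 to give a benzo-fused seven-membered sulfone; the two C–S bonds; C1–C11 (Ireland–Claisen); the ester C–O that joins arene and side-chain fragments; C8a–C1 and C4a–C4 back to the bromo-diphenol; C13–C14 back to crotonaldehyde.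
Enabling feature: C1 and C4 are benzylic stereocentres kept apart by the stereochemically silent C2–C3 bridge of ring B, so ring B can be closed last at a bond that carries no stereochemistry.
Forward order: the arene receives the C4 arm and an acetic acid arm, is esterified with the side-chain allylic alcohol and rearranged; the two CH2O arms are bridged by sulfur, and ring B arises by contraction of the sulfone; desilylation, acylation, saturation and acidolysis finish.
Stereochemistry: C15 from (S)-3-bromo-2-methylpropan-1-ol; C4 from a catalyst-controlled hydroboration; C11 by chirality transfer from a CBS-set carbinol and C1 from the chair Ireland–Claisen transition state.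

Key step: step 20

**Remarks on the chemistry**

- Assumption: the sense of induction of the cobalt catalyst in step 6 is assigned on first use, and the ligand antipode that leads to the (2S)-alcohol 8 is then employed.
- The phenol is carried as a 4-methoxybenzyl (PMB) ether so that the final acidolysis frees phenol and acid together.
- The C12=C13 alkene left by the rearrangement is a spectator through the key step and is saturated together with C2=C3.

**Route**

Step 1
Reactants: 1 4-bromo-3,5-dihydroxybenzoic acid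
Product: 2 tert-butyl 4-bromo-3,5-dihydroxybenzoate
Conditions: Me2NCH(Ot-Bu)2 (4 equiv), toluene, 80 °C
Reagents that add atoms: N,N-dimethylformamide di-tert-butyl acetal, CN(C)C(OC(C)(C)C)OC(C)(C)C
Why: Acetal-mediated tert-butyl esterification alkylates the carboxylate while the less acidic phenols stay free, and the tert-butyl ester is chosen because it resists the hydroxide, sulfide and hydride reagents used later.

Step 2
Reactants: 2 tert-butyl 4-bromo-3,5-dihydroxybenzoate
Product: 3 tert-butyl 4-bromo-3-hydroxy-5-[(4-methoxybenzyl)oxy]benzoate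
Conditions: PMBCl (1.0 equiv), K2CO3 (1.0 equiv), DMF, rt; unreacted 2 recycled
Reagents that add atoms: 4-methoxybenzyl chloride, COc1ccc(CCl)cc1
Why: Williamson etherification of one of two equivalent phenols is a statistical desymmetrisation that should give the mono-ether as main product beside recoverable diphenol and bis-ether.

Step 3
Reactants: 3 tert-butyl 4-bromo-3-hydroxy-5-[(4-methoxybenzyl)oxy]benzoate
Product: 4 tert-butyl 3-hydroxy-5-[(4-methoxybenzyl)oxy]-4-(prop-1-en-2-yl)benzoate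
Conditions: isopropenyl-Bpin (1.5 equiv), Pd(OAc)2 (5 mol %), SPhos (10 mol %), K3PO4, toluene/H2O, 90 °C
Reagents that add atoms: 4,4,5,5-tetramethyl-2-(prop-1-en-2-yl)-1,3,2-dioxaborolane, CC(=C)B1OC(C)(C)C(C)(C)O1
Why: Suzuki–Miyaura coupling at a bromide that is flanked by two oxygens but activated by the para ester is within reach of a dialkylbiarylphosphine catalyst, and the free phenol is tolerated as its phenoxide.

Step 4
Reactants: 4 tert-butyl 3-hydroxy-5-[(4-methoxybenzyl)oxy]-4-(prop-1-en-2-yl)benzoate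
Product: 5 tert-butyl 3-[(4-methoxybenzyl)oxy]-4-(prop-1-en-2-yl)-5-[(trifluoromethanesulfonyl)oxy]benzoate
Conditions: PhNTf2, Et3N, DMAP (cat.), CH2Cl2, rt
Reagents that add atoms: N-phenyl-bis(trifluoromethanesulfonimide), O=S(=O)(N(c1ccccc1)S(=O)(=O)C(F)(F)F)C(F)(F)F
Why: Phenol triflation with the mild triflimide reagent avoids the strong acid that would dimerise an ortho-isopropenylphenol.

Step 5
Reactants: 5 tert-butyl 3-[(4-methoxybenzyl)oxy]-4-(prop-1-en-2-yl)-5-[(trifluoromethanesulfonyl)oxy]benzoate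
Product: 6 tert-butyl 3-(2-methoxy-2-oxoethyl)-5-[(4-methoxybenzyl)oxy]-4-(prop-1-en-2-yl)benzoate
Conditions: BrZnCH2CO2Me (2 equiv, from methyl bromoacetate and Zn dust in THF), Pd2(dba)3 (2.5 mol %), XPhos (10 mol %), THF, 60 °C
Reagents that add atoms: (2-methoxy-2-oxoethyl)zinc bromide, COC(=O)C[Zn]Br
Why: Negishi-type coupling of a Reformatsky reagent with an aryl triflate forms the C8a–C1 bond under neutral conditions that leave both esters and the alkene untouched.

Step 6
Reactants: 6 tert-butyl 3-(2-methoxy-2-oxoethyl)-5-[(4-methoxybenzyl)oxy]-4-(prop-1-en-2-yl)benzoate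
Product: 8 tert-butyl 4-[(2S)-1-hydroxypropan-2-yl]-3-(2-methoxy-2-oxoethyl)-5-[(4-methoxybenzyl)oxy]benzoate, via alkyl pinacol boronate 7 (not isolated)
Conditions: (IPO)CoCl2 (2 mol %; IPO = enantiopure iminopyridine–oxazoline pincer ligand, antipode selected for the 2S product), NaBHEt3 (4 mol %), HBpin (1.2 equiv), THF, rt; then NaBO3·4H2O, THF/H2O, 0 °C to rt
Reagents that add atoms: sodium perborate, [Na+].[O-]OB=O
Why: Cobalt-catalysed asymmetric anti-Markovnikov hydroboration of a 1,1-disubstituted aryl alkene followed by stereoretentive C–B oxidation sets C4 by catalyst control of the face to which hydrogen is delivered.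

Step 7
Reactants: 8 tert-butyl 4-[(2S)-1-hydroxypropan-2-yl]-3-(2-methoxy-2-oxoethyl)-5-[(4-methoxybenzyl)oxy]benzoate
Product: 9 tert-butyl 3-(2-methoxy-2-oxoethyl)-5-[(4-methoxybenzyl)oxy]-4-[(2S)-1-(triethylsilyloxy)propan-2-yl]benzoate
Conditions: TESCl, imidazole, CH2Cl2, 0 °C
Reagents that add atoms: chlorotriethylsilane, CC[Si](Cl)(CC)CC
Why: Silylation masks the C3 hydroxyl as a triethylsilyl ether that can later be removed by mild acid in the presence of the side-chain tert-butyldimethylsilyl ether.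

Step 8
Reactants: 9 tert-butyl 3-(2-methoxy-2-oxoethyl)-5-[(4-methoxybenzyl)oxy]-4-[(2S)-1-(triethylsilyloxy)propan-2-yl]benzoate
Product: 10 {5-(tert-butoxycarbonyl)-3-[(4-methoxybenzyl)oxy]-2-[(2S)-1-(triethylsilyloxy)propan-2-yl]phenyl}acetic acid
Conditions: LiOH·H2O, THF/MeOH/H2O, 0 °C to rt; then cold dilute HCl to pH 4
Reagents that add atoms: lithium hydroxide, [Li+].[OH-]
Why: Saponification cleaves the unhindered methyl arylacetate while the tert-butyl benzoate is sterically shielded from hydroxide and the silyl and benzyl-type ethers are base-stable.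

Step 9
Reactants: 11 (S)-3-bromo-2-methylpropan-1-ol
Product: 12 (S)-(3-bromo-2-methylpropoxy)(tert-butyl)dimethylsilane
Conditions: TBSCl, imidazole, CH2Cl2, rt
Reagents that add atoms: tert-butyldimethylsilyl chloride, CC(C)(C)[Si](C)(C)Cl
Why: Silylation protects the future C16 hydroxyl, and the C15 stereocentre comes unchanged from the chiral pool.

Step 10
Reactants: 12 (S)-(3-bromo-2-methylpropoxy)(tert-butyl)dimethylsilane; 13 (E)-but-2-enal (crotonaldehyde)
Product: 15 (2E,6R)-7-(tert-butyldimethylsilyloxy)-6-methylhept-2-en-4-ol as both C4 epimers, via Grignard reagent 14 (not isolated)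
Conditions: Mg turnings, THF, 45 °C; then 13, THF, −78 °C; H2O quench
Reagents that add atoms: none
Why: Grignard 1,2-addition to the enal forms the C13–C14 bond, and the uncontrolled carbinol centre is corrected by the following oxidation–reduction pair.

Step 11
Reactants: 15 (2E,6R)-7-(tert-butyldimethylsilyloxy)-6-methylhept-2-en-4-ol
Product: 16 (2E,6R)-7-(tert-butyldimethylsilyloxy)-6-methylhept-2-en-4-one
Conditions: Dess–Martin periodinane, CH2Cl2, 0 °C to rt
Reagents that add atoms: none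
Why: Dess–Martin oxidation of the allylic alcohol gives the enone without touching the (E)-alkene or the methyl-bearing centre, which is β to the carbonyl and not epimerisable.

Step 12
Reactants: 16 (2E,6R)-7-(tert-butyldimethylsilyloxy)-6-methylhept-2-en-4-one
Product: 17 (2E,4R,6R)-7-(tert-butyldimethylsilyloxy)-6-methylhept-2-en-4-ol
Conditions: (S)-2-methyl-CBS-oxazaborolidine (0.2 equiv), catecholborane (1.8 equiv), toluene, −78 °C
Reagents that add atoms: none
Why: Corey–Bakshi–Shibata reduction, in which the propenyl group plays the large substituent, should deliver hydride under catalyst control to give the (4R)-allylic alcohol.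

Step 13
Reactants: 10 {5-(tert-butoxycarbonyl)-3-[(4-methoxybenzyl)oxy]-2-[(2S)-1-(triethylsilyloxy)propan-2-yl]phenyl}acetic acid; 17 (2E,4R,6R)-7-(tert-butyldimethylsilyloxy)-6-methylhept-2-en-4-ol
Product: 18 tert-butyl 3-(2-{[(2E,4R,6R)-7-(tert-butyldimethylsilyloxy)-6-methylhept-2-en-4-yl]oxy}-2-oxoethyl)-5-[(4-methoxybenzyl)oxy]-4-[(2S)-1-(triethylsilyloxy)propan-2-yl]benzoate
Conditions: DCC, DMAP (cat.), CH2Cl2, 0 °C to rt
Reagents that add atoms: none
Why: Steglich esterification joins the two fragments at the acyl carbon, so the carbinol configuration is retained.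

Step 14
Reactants: 18 the allylic arylacetate
Product: 21 (2S,3S,4E,7R)-2-{5-(tert-butoxycarbonyl)-3-[(4-methoxybenzyl)oxy]-2-[(2S)-1-(triethylsilyloxy)propan-2-yl]phenyl}-8-(tert-butyldimethylsilyloxy)-3,7-dimethyloct-4-enoic acid, via silyl ketene acetal 19 (not isolated), via trimethylsilyl ester 20 (not isolated)
Conditions: LiHMDS (1.2 equiv), THF/DMPU (4:1), −78 °C; TMSCl; −78 °C to rt, then 45 °C; H2O, pH 5 buffer
Reagents that add atoms: none
Why: In this Ireland–Claisen rearrangement the arylacetate is expected to enolise to the Z(O)-enolate, so the chair transition state with the CH2 chain equatorial transfers the (4R)-carbinol chirality to C11 and, with the (E)-alkene, gives the syn C1/C11 pair while forming the C1–C11 bond and the (E)-C12=C13 alkene.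

Step 15
Reactants: 21 the rearranged acid
Product: 23 tert-butyl 3-[(2S,3S,4E,7R)-8-(tert-butyldimethylsilyloxy)-1-hydroxy-3,7-dimethyloct-4-en-2-yl]-5-[(4-methoxybenzyl)oxy]-4-[(2S)-1-(triethylsilyloxy)propan-2-yl]benzoate, via mixed carbonic anhydride 22 (not isolated)
Conditions: i-BuOCOCl, N-methylmorpholine, THF, −15 °C; then NaBH4, H2O, 0 °C
Reagents that add atoms: none
Why: Mixed-anhydride activation followed by borohydride reduction converts only the activated acyl group into C2H2OH and, unlike borane, leaves the C12=C13 alkene and the tert-butyl ester alone.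

Step 16
Reactants: 23 the primary alcohol with the C3 triethylsilyl ether
Product: 24 tert-butyl 3-[(2S,3S,4E,7R)-8-(tert-butyldimethylsilyloxy)-1-hydroxy-3,7-dimethyloct-4-en-2-yl]-4-[(2S)-1-hydroxypropan-2-yl]-5-[(4-methoxybenzyl)oxy]benzoate
Conditions: PPTS (0.2 equiv), MeOH/CH2Cl2, 0 °C to rt
Reagents that add atoms: none
Why: Acid-catalysed methanolysis removes the triethylsilyl ether much faster than the primary tert-butyldimethylsilyl ether, so only the C3 hydroxyl is released.

Step 17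
Reactants: 24 the C2,C3-diol
Product: 25 bis(methanesulfonate) of diol 24
Conditions: MsCl, Et3N, CH2Cl2, 0 °C
Reagents that add atoms: methanesulfonyl chloride, CS(=O)(=O)Cl
Why: Sulfonylation activates both primary arm hydroxyls for displacement without touching C1 or C4.

Step 18
Reactants: 25 the dimesylate
Product: 27 tert-butyl (1S,5S)-5-[(2S,3E,6R)-7-(tert-butyldimethylsilyloxy)-6-methylhept-3-en-2-yl]-9-[(4-methoxybenzyl)oxy]-1-methyl-2,3,4,5-tetrahydro-1H-3-benzothiepine-7-carboxylate, via thiolate mesylate 26 (not isolated)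
Conditions: Na2S·9H2O (1.5 equiv), DMF, 0.01 M, slow addition, 50 °C
Reagents that add atoms: sodium sulfide, [Na+].[Na+].[S-2]
Why: Double SN2 thioetherification closes the seven-membered sulfide with help from the ortho-phenylene tether, and both stereocentres are β to the reacting carbons and therefore untouched.

Step 19
Reactants: 27 the cyclic sulfide
Product: 29 the 3,3-dioxide (sulfone) of 27, via sulfoxide 28 (not isolated)
Conditions: (NH4)6Mo7O24·4H2O (10 mol %), 30% H2O2 (4 equiv), EtOH, 0 °C to rt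
Reagents that add atoms: hydrogen peroxide, OO
Why: Molybdate-catalysed peroxide oxidation takes the sulfide through the sulfoxide to the sulfone chemoselectively in the presence of the disubstituted alkene and the electron-rich benzyl ether.

Step 20
Reactants: 29 the benzo-fused seven-membered sulfone
Product: 32 tert-butyl (5R,8S)-8-[(2S,3E,6R)-7-(tert-butyldimethylsilyloxy)-6-methylhept-3-en-2-yl]-4-[(4-methoxybenzyl)oxy]-5-methyl-5,8-dihydronaphthalene-2-carboxylate, via α-bromo sulfone 30 (not isolated), via episulfone 31 (not isolated)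
Conditions: CBr2F2 (5 equiv), KOH on Al2O3, t-BuOH/CH2Cl2, 0 °C to rt
Reagents that add atoms: none
Why: Hydroxide deprotonates an α-sulfonyl CH2 (C2 or C3, both leading to the same product), the carbanion is brominated by halophilic attack on CBr2F2, and a second deprotonation at the α'-carbon is followed by 1,3-displacement of bromide to the ring-fused episulfone, which loses SO2 in a cheletropic step. The closest known reaction type is the Ramberg–Bäcklund ring contraction of cyclic sulfones to cycloalkenes with in-situ halogenation. Ring B is closed by the 3-exo-tet displacement that makes the C2–C3 bond inside the seven-membered ring, so the six-membered carbocycle arises by contraction and its alkene is necessarily cis. No new stereocentre remains, because the transient centres at C2 and C3 vanish with SO2 and the trans C1/C4 relationship is carried in from steps 6 and 14. The selectivity needed is deprotonation only α to sulfur, which is secured because C1–H and C4–H are β to the sulfone and merely benzylic, the tert-butyl ester resists hydroxide and difluorocarbene does not add to the two alkenes. Because C1–H and C4–H become doubly activated in the product, the reaction is kept cold and stopped at full conversion to avoid migration of the alkene into conjugation.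

Step 21
Reactants: 32 the 5,8-dihydronaphthalene silyl ether
Product: 33 tert-butyl (5R,8S)-8-[(2S,3E,6R)-7-hydroxy-6-methylhept-3-en-2-yl]-4-[(4-methoxybenzyl)oxy]-5-methyl-5,8-dihydronaphthalene-2-carboxylate
Conditions: TBAF, AcOH (1:1), THF, rt
Reagents that add atoms: none
Why: Fluoride desilylation buffered with acetic acid frees the C16 hydroxyl without exposing the doubly activated C1–H and C4–H to a strong base.

Step 22
Reactants: 33 the primary alcohol
Product: 34 tert-butyl (5R,8S)-4-[(4-methoxybenzyl)oxy]-5-methyl-8-[(2S,3E,6R)-6-methyl-7-(3-phenylpropanoyloxy)hept-3-en-2-yl]-5,8-dihydronaphthalene-2-carboxylate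
Conditions: PhCH2CH2COCl, pyridine, DMAP (cat.), CH2Cl2, 0 °C
Reagents that add atoms: 3-phenylpropanoyl chloride, O=C(Cl)CCc1ccccc1
Why: Acylation of the only free hydroxyl installs the 3-phenylpropanoate while the phenol is still masked.

Step 23
Reactants: 34 the diene ester
Product: 35 tert-butyl (5R,8S)-4-[(4-methoxybenzyl)oxy]-5-methyl-8-[(2S,6R)-6-methyl-7-(3-phenylpropanoyloxy)heptan-2-yl]-5,6,7,8-tetrahydronaphthalene-2-carboxylate
Conditions: H2 (1 atm), PtO2 (5 mol %), EtOAc, rt
Reagents that add atoms: none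
Why: Heterogeneous hydrogenation over platinum rather than palladium saturates both disubstituted alkenes with little double-bond migration, so C1, C4 and C11 are not erased and no new stereocentre is created.

Step 24
Reactants: 35 the fully saturated protected ester
Product: 36 (5R,8S)-4-hydroxy-5-methyl-8-[(2S,6R)-6-methyl-7-(3-phenylpropanoyloxy)heptan-2-yl]-5,6,7,8-tetrahydronaphthalene-2-carboxylic acid
Conditions: TFA/CH2Cl2 (1:3), anisole (5 equiv), 0 °C to rt
Reagents that add atoms: none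
Why: Acidolysis cleaves the tert-butyl ester through the tert-butyl cation and the aryl 4-methoxybenzyl ether through a benzylic cation trapped by anisole, while the primary alkyl ester is stable to anhydrous trifluoroacetic acid.

**Compound list**

1 | 4-bromo-3,5-dihydroxybenzoic acid | O=C(O)c1cc(O)c(Br)c(O)c1 | starting material
2 | tert-butyl 4-bromo-3,5-dihydroxybenzoate | CC(C)(C)OC(=O)c1cc(O)c(Br)c(O)c1 | intermediate
3 | tert-butyl 4-bromo-3-hydroxy-5-[(4-methoxybenzyl)oxy]benzoate | CC(C)(C)OC(=O)c1cc(O)c(Br)c(OCc2ccc(OC)cc2)c1 | intermediate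
4 | tert-butyl 3-hydroxy-5-[(4-methoxybenzyl)oxy]-4-(prop-1-en-2-yl)benzoate | CC(C)(C)OC(=O)c1cc(O)c(C(C)=C)c(OCc2ccc(OC)cc2)c1 | intermediate
5 | tert-butyl 3-[(4-methoxybenzyl)oxy]-4-(prop-1-en-2-yl)-5-[(trifluoromethanesulfonyl)oxy]benzoate | CC(C)(C)OC(=O)c1cc(OS(=O)(=O)C(F)(F)F)c(C(C)=C)c(OCc2ccc(OC)cc2)c1 | intermediate
6 | tert-butyl 3-(2-methoxy-2-oxoethyl)-5-[(4-methoxybenzyl)oxy]-4-(prop-1-en-2-yl)benzoate | CC(C)(C)OC(=O)c1cc(CC(=O)OC)c(C(C)=C)c(OCc2ccc(OC)cc2)c1 | intermediate
7 | tert-butyl 3-(2-methoxy-2-oxoethyl)-5-[(4-methoxybenzyl)oxy]-4-[(2R)-1-(4,4,5,5-tetramethyl-1,3,2-dioxaborolan-2-yl)propan-2-yl]benzoate | CC(C)(C)OC(=O)c1cc(CC(=O)OC)c([C@H](C)CB2OC(C)(C)C(C)(C)O2)c(OCc2ccc(OC)cc2)c1 | intermediate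
8 | tert-butyl 4-[(2S)-1-hydroxypropan-2-yl]-3-(2-methoxy-2-oxoethyl)-5-[(4-methoxybenzyl)oxy]benzoate | CC(C)(C)OC(=O)c1cc(CC(=O)OC)c([C@H](C)CO)c(OCc2ccc(OC)cc2)c1 | intermediate
9 | tert-butyl 3-(2-methoxy-2-oxoethyl)-5-[(4-methoxybenzyl)oxy]-4-[(2S)-1-(triethylsilyloxy)propan-2-yl]benzoate | CC(C)(C)OC(=O)c1cc(CC(=O)OC)c([C@H](C)CO[Si](CC)(CC)CC)c(OCc2ccc(OC)cc2)c1 | intermediate
10 | {5-(tert-butoxycarbonyl)-3-[(4-methoxybenzyl)oxy]-2-[(2S)-1-(triethylsilyloxy)propan-2-yl]phenyl}acetic acid | CC(C)(C)OC(=O)c1cc(CC(=O)O)c([C@H](C)CO[Si](CC)(CC)CC)c(OCc2ccc(OC)cc2)c1 | intermediate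
11 | (S)-3-bromo-2-methylpropan-1-ol | BrC[C@@H](C)CO | starting material
12 | (S)-(3-bromo-2-methylpropoxy)(tert-butyl)dimethylsilane | BrC[C@@H](C)CO[Si](C)(C)C(C)(C)C | intermediate
13 | (E)-but-2-enal (crotonaldehyde) | C/C=C/C=O | starting material
14 | [(2S)-3-(tert-butyldimethylsilyloxy)-2-methylpropyl]magnesium bromide | Br[Mg]C[C@@H](C)CO[Si](C)(C)C(C)(C)C | intermediate
15 | (2E,6R)-7-(tert-butyldimethylsilyloxy)-6-methylhept-2-en-4-ol, both C4 epimers | C/C=C/C(O)C[C@@H](C)CO[Si](C)(C)C(C)(C)C | intermediate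
16 | (2E,6R)-7-(tert-butyldimethylsilyloxy)-6-methylhept-2-en-4-one | C/C=C/C(=O)C[C@@H](C)CO[Si](C)(C)C(C)(C)C | intermediate
17 | (2E,4R,6R)-7-(tert-butyldimethylsilyloxy)-6-methylhept-2-en-4-ol | C/C=C/[C@H](O)C[C@@H](C)CO[Si](C)(C)C(C)(C)C | intermediate
18 | tert-butyl 3-(2-{[(2E,4R,6R)-7-(tert-butyldimethylsilyloxy)-6-methylhept-2-en-4-yl]oxy}-2-oxoethyl)-5-[(4-methoxybenzyl)oxy]-4-[(2S)-1-(triethylsilyloxy)propan-2-yl]benzoate | CC(C)(C)OC(=O)c1cc(CC(=O)O[C@@H](/C=C/C)C[C@@H](C)CO[Si](C)(C)C(C)(C)C)c([C@H](C)CO[Si](CC)(CC)CC)c(OCc2ccc(OC)cc2)c1 | intermediate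
19 | (Z)-O-trimethylsilyl ketene acetal of ester 18 (aryl cis to OSiMe3) | C/C=C/[C@@H](C[C@@H](C)CO[Si](C)(C)C(C)(C)C)O/C(O[Si](C)(C)C)=C/c1cc(C(=O)OC(C)(C)C)cc(OCc2ccc(OC)cc2)c1[C@H](C)CO[Si](CC)(CC)CC | intermediate
20 | trimethylsilyl ester of acid 21 | C[C@H](C/C=C/[C@H](C)[C@H](C(=O)O[Si](C)(C)C)c1cc(C(=O)OC(C)(C)C)cc(OCc2ccc(OC)cc2)c1[C@H](C)CO[Si](CC)(CC)CC)CO[Si](C)(C)C(C)(C)C | intermediate
21 | (2S,3S,4E,7R)-2-{5-(tert-butoxycarbonyl)-3-[(4-methoxybenzyl)oxy]-2-[(2S)-1-(triethylsilyloxy)propan-2-yl]phenyl}-8-(tert-butyldimethylsilyloxy)-3,7-dimethyloct-4-enoic acid | C[C@H](C/C=C/[C@H](C)[C@H](C(=O)O)c1cc(C(=O)OC(C)(C)C)cc(OCc2ccc(OC)cc2)c1[C@H](C)CO[Si](CC)(CC)CC)CO[Si](C)(C)C(C)(C)C | intermediate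
22 | isobutyl carbonic mixed anhydride of acid 21 | C[C@H](C/C=C/[C@H](C)[C@H](C(=O)OC(=O)OCC(C)C)c1cc(C(=O)OC(C)(C)C)cc(OCc2ccc(OC)cc2)c1[C@H](C)CO[Si](CC)(CC)CC)CO[Si](C)(C)C(C)(C)C | intermediate
23 | tert-butyl 3-[(2S,3S,4E,7R)-8-(tert-butyldimethylsilyloxy)-1-hydroxy-3,7-dimethyloct-4-en-2-yl]-5-[(4-methoxybenzyl)oxy]-4-[(2S)-1-(triethylsilyloxy)propan-2-yl]benzoate | C[C@H](C/C=C/[C@H](C)[C@H](CO)c1cc(C(=O)OC(C)(C)C)cc(OCc2ccc(OC)cc2)c1[C@H](C)CO[Si](CC)(CC)CC)CO[Si](C)(C)C(C)(C)C | intermediate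
24 | tert-butyl 3-[(2S,3S,4E,7R)-8-(tert-butyldimethylsilyloxy)-1-hydroxy-3,7-dimethyloct-4-en-2-yl]-4-[(2S)-1-hydroxypropan-2-yl]-5-[(4-methoxybenzyl)oxy]benzoate | C[C@H](C/C=C/[C@H](C)[C@H](CO)c1cc(C(=O)OC(C)(C)C)cc(OCc2ccc(OC)cc2)c1[C@H](C)CO)CO[Si](C)(C)C(C)(C)C | intermediate
25 | bis(methanesulfonate) of diol 24 | C[C@H](C/C=C/[C@H](C)[C@H](COS(C)(=O)=O)c1cc(C(=O)OC(C)(C)C)cc(OCc2ccc(OC)cc2)c1[C@H](C)COS(C)(=O)=O)CO[Si](C)(C)C(C)(C)C | intermediate
26 | sodium thiolate after the first displacement (taken at the less hindered C3 arm, C2 mesylate still in place) | C[C@H](C/C=C/[C@H](C)[C@H](COS(C)(=O)=O)c1cc(C(=O)OC(C)(C)C)cc(OCc2ccc(OC)cc2)c1[C@H](C)C[S-])CO[Si](C)(C)C(C)(C)C.[Na+] | intermediate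
27 | tert-butyl (1S,5S)-5-[(2S,3E,6R)-7-(tert-butyldimethylsilyloxy)-6-methylhept-3-en-2-yl]-9-[(4-methoxybenzyl)oxy]-1-methyl-2,3,4,5-tetrahydro-1H-3-benzothiepine-7-carboxylate | C[C@H](C/C=C/[C@H](C)[C@@H]1CSC[C@@H](C)c2c(OCc3ccc(OC)cc3)cc(C(=O)OC(C)(C)C)cc21)CO[Si](C)(C)C(C)(C)C | intermediate
28 | 3-oxide (sulfoxide) of 27, configuration at sulfur not defined | C[C@H](C/C=C/[C@H](C)[C@@H]1CS(=O)C[C@@H](C)c2c(OCc3ccc(OC)cc3)cc(C(=O)OC(C)(C)C)cc21)CO[Si](C)(C)C(C)(C)C | intermediate
29 | 3,3-dioxide (sulfone) of 27, (1S,5S) | C[C@H](C/C=C/[C@H](C)[C@@H]1CS(=O)(=O)C[C@@H](C)c2c(OCc3ccc(OC)cc3)cc(C(=O)OC(C)(C)C)cc21)CO[Si](C)(C)C(C)(C)C | intermediate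
30 | α-bromo sulfone (bromine drawn on the CH2 next to the methyl-bearing carbon; the regioisomer converges on the same alkene) | C[C@H](C/C=C/[C@H](C)[C@@H]1CS(=O)(=O)C(Br)[C@@H](C)c2c(OCc3ccc(OC)cc3)cc(C(=O)OC(C)(C)C)cc21)CO[Si](C)(C)C(C)(C)C | intermediate
31 | episulfone (thiirane 1,1-dioxide fused across C2–C3 of the nascent ring B) | C[C@H](C/C=C/[C@H](C)[C@@H]1C2C(S2(=O)=O)[C@@H](C)c2c(OCc3ccc(OC)cc3)cc(C(=O)OC(C)(C)C)cc21)CO[Si](C)(C)C(C)(C)C | intermediate
32 | tert-butyl (5R,8S)-8-[(2S,3E,6R)-7-(tert-butyldimethylsilyloxy)-6-methylhept-3-en-2-yl]-4-[(4-methoxybenzyl)oxy]-5-methyl-5,8-dihydronaphthalene-2-carboxylate | C[C@H](C/C=C/[C@H](C)[C@@H]1C=C[C@@H](C)c2c(OCc3ccc(OC)cc3)cc(C(=O)OC(C)(C)C)cc21)CO[Si](C)(C)C(C)(C)C | intermediate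
33 | tert-butyl (5R,8S)-8-[(2S,3E,6R)-7-hydroxy-6-methylhept-3-en-2-yl]-4-[(4-methoxybenzyl)oxy]-5-methyl-5,8-dihydronaphthalene-2-carboxylate | C[C@H](C/C=C/[C@H](C)[C@@H]1C=C[C@@H](C)c2c(OCc3ccc(OC)cc3)cc(C(=O)OC(C)(C)C)cc21)CO | intermediate
34 | tert-butyl (5R,8S)-4-[(4-methoxybenzyl)oxy]-5-methyl-8-[(2S,3E,6R)-6-methyl-7-(3-phenylpropanoyloxy)hept-3-en-2-yl]-5,8-dihydronaphthalene-2-carboxylate | C[C@H](C/C=C/[C@H](C)[C@@H]1C=C[C@@H](C)c2c(OCc3ccc(OC)cc3)cc(C(=O)OC(C)(C)C)cc21)COC(=O)CCc1ccccc1 | intermediate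
35 | tert-butyl (5R,8S)-4-[(4-methoxybenzyl)oxy]-5-methyl-8-[(2S,6R)-6-methyl-7-(3-phenylpropanoyloxy)heptan-2-yl]-5,6,7,8-tetrahydronaphthalene-2-carboxylate | C[C@H](CCC[C@H](C)[C@@H]1CC[C@@H](C)c2c(OCc3ccc(OC)cc3)cc(C(=O)OC(C)(C)C)cc21)COC(=O)CCc1ccccc1 | intermediate
36 | (5R,8S)-4-hydroxy-5-methyl-8-[(2S,6R)-6-methyl-7-(3-phenylpropanoyloxy)heptan-2-yl]-5,6,7,8-tetrahydronaphthalene-2-carboxylic acid (CNP0511546.1) | C[C@H](CCC[C@H](C)[C@@H]1CC[C@@H](C)c2c(O)cc(C(=O)O)cc21)COC(=O)CCc1ccccc1 | target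

**Step count**

Total: 24 steps. Longest linear sequence: 20 steps (steps 1–8 and 13–24, from 1 to 36); the side-chain fragment takes 4 steps (9–12) before the union in step 13.

**Steps most likely to fail, with fallbacks**

1. Step 20 (ring contraction). The in-situ halogenation may stall or go twice on the hindered α-carbons. The basic medium may also move the new C2=C3 double bond into conjugation with the arene, or the dihydronaphthalene may be dehydrogenated; either would erase C1 or C4. The fallback makes the same C2–C3 bond reductively, without sulfur. It sets out from dimesylate 25. Finkelstein exchange (NaI, acetone, reflux) should give the diiodide F1. Nickel-catalysed intramolecular reductive coupling of the two primary iodides (NiI2, 4,4'-di-tert-butyl-2,2'-bipyridine, Zn dust, DMA, rt, high dilution) should close ring B directly at the alkane level to the tetralin silyl ether F2. TBAF/AcOH should then give the tetralin alcohol F3, and 3-phenylpropanoyl chloride with pyridine the tetralin ester F4, which still holds the C12=C13 alkene. Hydrogenation over PtO2 brings the material back to the route at 35.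

2. Step 6 (hydroboration). The alkene sits between two ortho substituents and is twisted out of conjugation, so catalyst turnover may be slow and discrimination of the two alkene faces poor. The fallback gives up catalyst control and resolves instead. It sets out from alkene 6. Hydroboration with 9-BBN (THF, 60 °C) should give the B-alkyl-9-borabicyclononane adduct F5, and NaBO3 oxidation the racemic primary alcohol F6. DCC/DMAP esterification with (S)-2-methoxy-2-phenylacetic acid gives two diastereomeric esters, to be separated by chromatography or crystallisation into the ester of the (S)-alcohol F7 and the ester of the (R)-alcohol F8, the latter set aside. Methanolysis of F7 (K2CO3, MeOH) returns to the route at 8.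

3. Step 18 (thiepane closure). Basic sulfide may eliminate the β-branched mesylates to styrenes, or the first-formed thiolate may react between molecules and give oligomers instead of the seven-membered ring. The fallback introduces sulfur without base and closes the ring in a separate intramolecular step. It sets out from alcohol 23. Mitsunobu thioacetylation (PPh3, DIAD, AcSH, THF, 0 °C) should give the thioacetate F9. PPTS in MeOH removes the triethylsilyl group to give the hydroxy thioacetate F10, and MsCl/Et3N gives the mesylate thioacetate F11. K2CO3 in degassed MeOH at high dilution then frees the thiolate, which displaces the mesylate intramolecularly and comes back to the route at sulfide 27.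

**Further compounds**

F1 | step 20 | diiodide corresponding to dimesylate 25 | C[C@H](C/C=C/[C@H](C)[C@H](CI)c1cc(C(=O)OC(C)(C)C)cc(OCc2ccc(OC)cc2)c1[C@H](C)CI)CO[Si](C)(C)C(C)(C)C
F2 | step 20 | tert-butyl (5R,8S)-8-[(2S,3E,6R)-7-(tert-butyldimethylsilyloxy)-6-methylhept-3-en-2-yl]-4-[(4-methoxybenzyl)oxy]-5-methyl-5,6,7,8-tetrahydronaphthalene-2-carboxylate | C[C@H](C/C=C/[C@H](C)[C@@H]1CC[C@@H](C)c2c(OCc3ccc(OC)cc3)cc(C(=O)OC(C)(C)C)cc21)CO[Si](C)(C)C(C)(C)C
F3 | step 20 | tert-butyl (5R,8S)-8-[(2S,3E,6R)-7-hydroxy-6-methylhept-3-en-2-yl]-4-[(4-methoxybenzyl)oxy]-5-methyl-5,6,7,8-tetrahydronaphthalene-2-carboxylate | C[C@H](C/C=C/[C@H](C)[C@@H]1CC[C@@H](C)c2c(OCc3ccc(OC)cc3)cc(C(=O)OC(C)(C)C)cc21)CO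
F4 | step 20 | tert-butyl (5R,8S)-4-[(4-methoxybenzyl)oxy]-5-methyl-8-[(2S,3E,6R)-6-methyl-7-(3-phenylpropanoyloxy)hept-3-en-2-yl]-5,6,7,8-tetrahydronaphthalene-2-carboxylate | C[C@H](C/C=C/[C@H](C)[C@@H]1CC[C@@H](C)c2c(OCc3ccc(OC)cc3)cc(C(=O)OC(C)(C)C)cc21)COC(=O)CCc1ccccc1
F5 | step 6 | B-alkyl-9-borabicyclo[3.3.1]nonane adduct of alkene 6 (racemic) | CC(C)(C)OC(=O)c1cc(CC(=O)OC)c(C(C)CB2C3CCCC2CCC3)c(OCc2ccc(OC)cc2)c1
F6 | step 6 | racemic tert-butyl 4-(1-hydroxypropan-2-yl)-3-(2-methoxy-2-oxoethyl)-5-[(4-methoxybenzyl)oxy]benzoate | CC(C)(C)OC(=O)c1cc(CC(=O)OC)c(C(C)CO)c(OCc2ccc(OC)cc2)c1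
F7 | step 6 | (S)-2-methoxy-2-phenylacetate ester of the (2S)-alcohol 8 | CC(C)(C)OC(=O)c1cc(CC(=O)OC)c([C@H](C)COC(=O)[C@@H](OC)c2ccccc2)c(OCc2ccc(OC)cc2)c1
F8 | step 6 | (S)-2-methoxy-2-phenylacetate ester of the (2R)-alcohol (unwanted diastereomer) | CC(C)(C)OC(=O)c1cc(CC(=O)OC)c([C@@H](C)COC(=O)[C@@H](OC)c2ccccc2)c(OCc2ccc(OC)cc2)c1
F9 | step 18 | S-acetyl thioester at C2 of alcohol 23 (triethylsilyl ether retained) | C[C@H](C/C=C/[C@H](C)[C@H](CSC(C)=O)c1cc(C(=O)OC(C)(C)C)cc(OCc2ccc(OC)cc2)c1[C@H](C)CO[Si](CC)(CC)CC)CO[Si](C)(C)C(C)(C)C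
F10 | step 18 | hydroxy thioacetate (C3 hydroxyl free) | C[C@H](C/C=C/[C@H](C)[C@H](CSC(C)=O)c1cc(C(=O)OC(C)(C)C)cc(OCc2ccc(OC)cc2)c1[C@H](C)CO)CO[Si](C)(C)C(C)(C)C
F11 | step 18 | mesylate thioacetate (C3 methanesulfonate) | C[C@H](C/C=C/[C@H](C)[C@H](CSC(C)=O)c1cc(C(=O)OC(C)(C)C)cc(OCc2ccc(OC)cc2)c1[C@H](C)COS(C)(=O)=O)CO[Si](C)(C)C(C)(C)C
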